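**Plan**

- Retrosynthesis: cut the ester C3–O bond (core alcohol 13 + silyl-protected dienoic acid 21). Trace the diosphenol back to the C8 ketone (C7 oxidised last). Then cut the ring-A bonds C3–C4 and C5–C10 together as a retro-Diels–Alder to the acyclic acyl vinylallene 11.
- Enabling feature: ring A is a cyclohexene (C10–C1=C2–C3–C4–C5) whose fusion carbon C10 is sp2 and carries the ring-B double bond C9=C10. This is what an allene C9=C10=C1 leaves behind after a [4+2] across C10=C1–C2=C3, and ring B (C5–C6–C7–C8–C9–C10) is then the six-membered tether ring.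
- Forward: the chain C4–C10 is built linearly (Johnson–Claisen, Wittig, epoxidation, alkyne homologation) and C2–C3 are added by Pd coupling. Oxidation then triggers one cycloaddition that closes rings A and B together; ester union and ring-B oxidation follow.
- Stereochemistry: one catalytic epoxidation sets C9, and anti-SN2′ coupling converts it into the allene axis. The axis sets C5, the (E)-alkene sets C4 relative to C5, and the (E)-alkenylboronate sets C3 (all-cis). C8 and C9 are then erased, and boron is exchanged for oxygen with retention.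
- The side-chain centre C6′ comes from an organocatalytic α-hydroxymethylation of butanal.

Key step: step 7

Remark: core atoms carry eremophilane numbers (C3 carbinol, C4 and C5 methyl-bearing, C8 ketone, C7 enol carbon). The facial sense of the two prolinol silyl ether steps (4 and 9) is assigned from the usual steric model (attack anti to the diaryl(silyloxy)methyl group); the mirror-image catalyst, equally available, would be used if the sense proved opposite.

**Route**

Step 1
Reactants: 1 3-methylbut-3-en-2-ol (racemic)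
Product: 4 ethyl (E)-4-methylhex-4-enoate, via mixed orthoester 2 (not isolated), via ketene acetal 3 (not isolated)
Conditions: MeC(OEt)3 (6 equiv), EtCO2H (5 mol %), 140 °C, EtOH distilled off
Reagents that add atoms: triethyl orthoacetate CCOC(C)(OCC)OCC
Why: Johnson–Claisen rearrangement: exchange gives the mixed orthoester, loss of ethanol gives the ketene acetal, and its chair [3,3] shift with the carbinol methyl equatorial should deliver the (E)-trisubstituted alkene that later fixes the cis relation of the C4 and C5 methyl groups.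

Step 2
Reactants: 4 ethyl (E)-4-methylhex-4-enoate
Product: 5 (E)-4-methylhex-4-enal
Conditions: DIBAL-H (1.05 equiv), CH2Cl2, −78 °C; aq. Rochelle salt
Reagents that add atoms: none
Why: DIBAL-H half-reduction of an ester, in which the aluminium hemiacetal is stable at −78 °C and releases the aldehyde only on work-up while the isolated alkene is inert.

Step 3
Reactants: 5 (E)-4-methylhex-4-enal
Product: 6 (2E,6E)-6-methylocta-2,6-dienal
Conditions: Ph3P=CHCHO (1.1 equiv), PhMe, 80 °C
Reagents that add atoms: (triphenylphosphoranylidene)acetaldehyde O=CC=P(c1ccccc1)(c1ccccc1)c1ccccc1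
Why: Wittig olefination with a stabilised formyl ylide should give the (E)-enal and stop after one homologation because the conjugated product is much less electrophilic than 5.

Step 4
Reactants: 6 (2E,6E)-6-methylocta-2,6-dienal
Product: 7 (2S,3R)-3-[(E)-3-methylpent-3-en-1-yl]oxirane-2-carbaldehyde
Conditions: (S)-α,α-bis[3,5-bis(trifluoromethyl)phenyl]prolinol trimethylsilyl ether (10 mol %), 35 % aq. H2O2 (1.3 equiv), CH2Cl2, rt
Reagents that add atoms: hydrogen peroxide OO
Why: Iminium–enamine organocatalytic epoxidation of an enal: peroxide should add to the β-carbon of the (E)-iminium ion on the face away from the diaryl(silyloxy)methyl group and the enamine then closes the trans-oxirane, which sets C8 and C9 (C9 later controls the allene axis), while the nucleophilic oxidant leaves the electron-rich trisubstituted alkene alone.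

Step 5
Reactants: 7 (2S,3R)-3-[(E)-3-methylpent-3-en-1-yl]oxirane-2-carbaldehyde
Product: 8 (2R,3R)-2-ethynyl-3-[(E)-3-methylpent-3-en-1-yl]oxirane
Conditions: dimethyl (1-diazo-2-oxopropyl)phosphonate (1.3 equiv), K2CO3 (2 equiv), MeOH, 0 °C to rt
Reagents that add atoms: dimethyl (1-diazo-2-oxopropyl)phosphonate COP(=O)(OC)C(=[N+]=[N-])C(C)=O
Why: Seyferth–Gilbert homologation in the Ohira–Bestmann form: the diazomethylphosphonate anion freed by methanolysis adds to the aldehyde and collapses through a vinylidene carbene to the terminal alkyne under conditions mild enough to keep the oxirane and its non-enolisable α-centre intact (the descriptor at C2 changes only through the CIP order).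

Step 6
Reactants: 8 (2R,3R)-2-ethynyl-3-[(E)-3-methylpent-3-en-1-yl]oxirane; 9 (E)-1,2-bis(4,4,5,5-tetramethyl-1,3,2-dioxaborolan-2-yl)ethene
Product: 10 (1E,3Ra,6R,9E)-9-methyl-1-(4,4,5,5-tetramethyl-1,3,2-dioxaborolan-2-yl)undeca-1,3,4,9-tetraen-6-ol
Conditions: Pd(PPh3)4 (5 mol %), 9 (3 equiv), THF–H2O (10:1), 25–40 °C; chromatography to remove all palladium
Reagents that add atoms: none
Why: Palladium-catalysed anti-SN2′ Suzuki–Miyaura-type coupling of an alkynyl oxirane: Pd(0) should attack the alkyne terminus anti to the breaking C9–O bond, and transmetalation with one boron of 9 followed by reductive elimination with retention places the (E)-borylvinyl group on C1, so the C9 centre becomes the (Ra) allene axis while the carbinol centre is untouched and the excess of 9 suppresses double coupling.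

Step 7
Reactants: 10 (1E,3Ra,6R,9E)-9-methyl-1-(4,4,5,5-tetramethyl-1,3,2-dioxaborolan-2-yl)undeca-1,3,4,9-tetraen-6-ol
Product: 12 (4aR,5S,6S)-4a,5-dimethyl-6-(4,4,5,5-tetramethyl-1,3,2-dioxaborolan-2-yl)-4,4a,5,6-tetrahydronaphthalen-2(3H)-one, via allenyl ketone 11 (not isolated)
Conditions: Dess–Martin periodinane (1.2 equiv), NaHCO3, CH2Cl2, 0 °C; filtration through neutral alumina; then PhMe (0.01 M), BHT (cat.), 25 to 60 °C
Reagents that add atoms: none
Why: Oxidation of the α-allenol gives the acyl vinylallene 11, whose diene C10=C1–C2=C3 (the allene π bond remote from the ketone plus the (E)-borylvinyl group) should add across the tethered (E)-trisubstituted alkene C4=C5 in a concerted, asynchronous intramolecular Diels–Alder reaction; the closest known reaction type is the thermal intramolecular Diels–Alder reaction of vinylallenes tethered through the allene terminus, with centre-to-axis-to-centre chirality transfer. Ring A is closed by the [4+2] itself (bonds C3–C4 and C5–C10), and ring B arises as the six-membered tether ring C5–C6–C7–C8–C9=C10, the allene central carbon C10 becoming the sp2 fusion atom so that the C1=C2/C9=C10 diene of the target is formed directly. The quaternary centre C5 is set by the allene axis, because C8 on C9 lies on one face only of the C10=C1 π bond and the three-atom tether can deliver C5 to that face alone; C4 follows from suprafacial addition to the (E)-alkene (4-Me cis to 5-Me); C3 follows from the (E)-alkenylboronate, whose outside boron ends cis to the two methyl groups that the tether forces into the endo positions. The step needs periselectivity for [4+2] over [2+2], ene and oxa-diene modes and needs the allene to keep its configuration: the s-cis diene is easily reached because the allene terminus has no inside substituent, the unit O=C8–C9=C10 is held s-trans inside the forming ring B (which blocks the oxa-diene mode and pre-organises the tether), the electron-poor diene is matched with the electron-rich alkene, and neutral metal-free conditions should prevent racemisation or cycloisomerisation of the allenyl ketone.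

Step 8
Reactants: 12 (4aR,5S,6S)-4a,5-dimethyl-6-(4,4,5,5-tetramethyl-1,3,2-dioxaborolan-2-yl)-4,4a,5,6-tetrahydronaphthalen-2(3H)-one
Product: 13 (4aR,5R,6S)-6-hydroxy-4a,5-dimethyl-4,4a,5,6-tetrahydronaphthalen-2(3H)-one
Conditions: 30 % aq. H2O2, pH 7 phosphate buffer, THF, 0 °C to rt
Reagents that add atoms: hydrogen peroxide OO
Why: Oxidation of a secondary allylic boronate proceeds by a 1,2-shift from boron to oxygen with retention and without allylic transposition, which should give the C3 alcohol cis to both methyl groups, and at pH 7 the β,β-disubstituted dienone is not expected to be epoxidised.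

Step 9
Reactants: 14 butanal
Product: 16 ethyl (R,E)-4-(hydroxymethyl)hex-2-enoate, via (S)-2-(hydroxymethyl)butanal 15 (not isolated)
Conditions: 37 % aq. CH2O, (R)-α,α-diphenylprolinol trimethylsilyl ether (10 mol %), pH 7 phosphate buffer, PhMe, rt; then Ph3P=CHCO2Et (1.5 equiv), rt
Reagents that add atoms: formaldehyde C=O; ethyl (triphenylphosphoranylidene)acetate CCOC(=O)C=P(c1ccccc1)(c1ccccc1)c1ccccc1
Why: Enamine-catalysed α-hydroxymethylation with Wittig trapping: formaldehyde should attack the (E)-enamine on the face away from the diphenyl(silyloxy)methyl group, which sets the (S) centre, and the stabilised ylide converts the sensitive aldol in situ into the (E)-enoate before it can dimerise or racemise.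

Step 10
Reactants: 16 ethyl (R,E)-4-(hydroxymethyl)hex-2-enoate
Product: 17 ethyl (R,E)-4-[(tert-butyldimethylsilyloxy)methyl]hex-2-enoate
Conditions: TBSCl (1.2 equiv), imidazole (2 equiv), CH2Cl2, rt
Reagents that add atoms: tert-butyldimethylsilyl chloride CC(C)(C)[Si](C)(C)Cl
Why: Standard silylation of a primary alcohol with the silyl chloride and imidazole.

Step 11
Reactants: 17 ethyl (R,E)-4-[(tert-butyldimethylsilyloxy)methyl]hex-2-enoate
Product: 18 (R,E)-4-[(tert-butyldimethylsilyloxy)methyl]hex-2-en-1-ol
Conditions: DIBAL-H (2.2 equiv), CH2Cl2, −78 °C; aq. Rochelle salt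
Reagents that add atoms: none
Why: DIBAL-H reduces the conjugated ester by 1,2-addition to the allylic alcohol without touching the silyl ether or the allylic stereocentre.

Step 12
Reactants: 18 (R,E)-4-[(tert-butyldimethylsilyloxy)methyl]hex-2-en-1-ol
Product: 20 ethyl (2E,4E,6R)-6-[(tert-butyldimethylsilyloxy)methyl]octa-2,4-dienoate, via (R,E)-enal 19 (not isolated)
Conditions: activated MnO2 (10 equiv), Ph3P=CHCO2Et (1.3 equiv), CH2Cl2, rt
Reagents that add atoms: ethyl (triphenylphosphoranylidene)acetate CCOC(=O)C=P(c1ccccc1)(c1ccccc1)c1ccccc1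
Why: Tandem oxidation–Wittig reaction: manganese dioxide oxidises only the allylic alcohol and the enal is trapped at once by the stabilised ylide as the (2E,4E)-dienoate, so the γ-stereocentre of the enal is never exposed to base.

Step 13
Reactants: 20 ethyl (2E,4E,6R)-6-[(tert-butyldimethylsilyloxy)methyl]octa-2,4-dienoate
Product: 21 (2E,4E,6R)-6-[(tert-butyldimethylsilyloxy)methyl]octa-2,4-dienoic acid
Conditions: LiOH·H2O (3 equiv), THF–MeOH–H2O, rt; 1 M HCl to pH 4 at 0 °C
Reagents that add atoms: lithium hydroxide [Li+].[OH-]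
Why: Saponification cleaves the ethyl ester, and the ε-hydrogen of the dienoate is far too weakly acidic to epimerise under these conditions.

Step 14
Reactants: 21 (2E,4E,6R)-6-[(tert-butyldimethylsilyloxy)methyl]octa-2,4-dienoic acid; 13 (4aR,5R,6S)-6-hydroxy-4a,5-dimethyl-4,4a,5,6-tetrahydronaphthalen-2(3H)-one
Product: 23 (1R,2S,8aR)-1,8a-dimethyl-6-oxo-1,2,6,7,8,8a-hexahydronaphthalen-2-yl (2E,4E,6R)-6-[(tert-butyldimethylsilyloxy)methyl]octa-2,4-dienoate, via mixed anhydride 22 (not isolated)
Conditions: 2,4,6-trichlorobenzoyl chloride (1.2 equiv), Et3N, THF, rt; then 13, DMAP, PhMe, rt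
Reagents that add atoms: none
Why: Yamaguchi esterification: DMAP attacks the unhindered dienoyl carbonyl of the mixed anhydride and the acylpyridinium ion should acylate the hindered C3 alcohol with retention, since the C3–O bond is not broken.

Step 15
Reactants: 23 (1R,2S,8aR)-1,8a-dimethyl-6-oxo-1,2,6,7,8,8a-hexahydronaphthalen-2-yl (2E,4E,6R)-6-[(tert-butyldimethylsilyloxy)methyl]octa-2,4-dienoate
Product: 25 (1R,2S,7R,8aR)-7-hydroxy-1,8a-dimethyl-6-oxo-1,2,6,7,8,8a-hexahydronaphthalen-2-yl (2E,4E,6R)-6-[(tert-butyldimethylsilyloxy)methyl]octa-2,4-dienoate, via potassium enolate 24 (not isolated)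
Conditions: KHMDS (1.05 equiv), THF, −78 °C; (+)-(camphorsulfonyl)oxaziridine (1.3 equiv), −78 to −40 °C; aq. NH4Cl
Reagents that add atoms: (camphorsulfonyl)oxaziridine CC1(C)C2CCC13CS(=O)(=O)N4OC34C2
Why: Enolate hydroxylation with an N-sulfonyloxaziridine: kinetic deprotonation at C7 (the only sp3 α-carbon of the dienone) and oxygen transfer to the cross-conjugated enolate, expected on the face anti to the angular C5 methyl group (the new C7 centre is removed in step 16).

Step 16
Reactants: 25 (1R,2S,7R,8aR)-7-hydroxy-1,8a-dimethyl-6-oxo-1,2,6,7,8,8a-hexahydronaphthalen-2-yl (2E,4E,6R)-6-[(tert-butyldimethylsilyloxy)methyl]octa-2,4-dienoate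
Product: 27 (1R,2S,8aS)-7-hydroxy-1,8a-dimethyl-6-oxo-1,2,6,8a-tetrahydronaphthalen-2-yl (2E,4E,6R)-6-[(tert-butyldimethylsilyloxy)methyl]octa-2,4-dienoate, via 6,7-dione 26 (not isolated)
Conditions: Dess–Martin periodinane (1.5 equiv), NaHCO3, CH2Cl2, 0 °C to rt
Reagents that add atoms: none
Why: Dess–Martin oxidation of the α-ketol gives the 1,2-dione, which can enolise only towards C6 and should therefore tautomerise to the cross-conjugated diosphenol of the target.

Step 17
Reactants: 27 (1R,2S,8aS)-7-hydroxy-1,8a-dimethyl-6-oxo-1,2,6,8a-tetrahydronaphthalen-2-yl (2E,4E,6R)-6-[(tert-butyldimethylsilyloxy)methyl]octa-2,4-dienoate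
Product: 28 Septeremophilane E
Conditions: HF·pyridine, pyridine–THF, 0 °C to rt
Reagents that add atoms: none
Why: Fluoride-mediated cleavage of the primary silyl ether under buffered conditions should leave the allylic ester, the trienone and the diosphenol untouched.

**Compound list**

1 | 3-methylbut-3-en-2-ol (racemic) | CC(O)C(C)=C | starting material
2 | 1,1-diethoxy-1-[(3-methylbut-3-en-2-yl)oxy]ethane (mixed orthoester) | CCOC(C)(OCC)OC(C)C(C)=C | intermediate
3 | 1-ethoxy-1-[(3-methylbut-3-en-2-yl)oxy]ethene (ketene acetal) | CCOC(=C)OC(C)C(C)=C | intermediate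
4 | ethyl (E)-4-methylhex-4-enoate | CCOC(=O)CC/C(C)=C/C | intermediate
5 | (E)-4-methylhex-4-enal | O=CCC/C(C)=C/C | intermediate
6 | (2E,6E)-6-methylocta-2,6-dienal | O=C/C=C/CC/C(C)=C/C | intermediate
7 | (2S,3R)-3-[(E)-3-methylpent-3-en-1-yl]oxirane-2-carbaldehyde | O=C[C@H]1O[C@@H]1CC/C(C)=C/C | intermediate
8 | (2R,3R)-2-ethynyl-3-[(E)-3-methylpent-3-en-1-yl]oxirane | C#C[C@H]1O[C@@H]1CC/C(C)=C/C | intermediate
9 | (E)-1,2-bis(4,4,5,5-tetramethyl-1,3,2-dioxaborolan-2-yl)ethene | CC1(C)OB(OC1(C)C)/C=C/B1OC(C)(C)C(C)(C)O1 | starting material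
10 | (1E,3Ra,6R,9E)-9-methyl-1-(4,4,5,5-tetramethyl-1,3,2-dioxaborolan-2-yl)undeca-1,3,4,9-tetraen-6-ol | CC1(C)OB(OC1(C)C)/C=C/C([H])=[C@]=C([H])[C@H](O)CC/C(C)=C/C | intermediate
11 | (1E,3Ra,9E)-9-methyl-1-(4,4,5,5-tetramethyl-1,3,2-dioxaborolan-2-yl)undeca-1,3,4,9-tetraen-6-one | CC1(C)OB(OC1(C)C)/C=C/C([H])=[C@]=C([H])C(=O)CC/C(C)=C/C | intermediate
12 | (4aR,5S,6S)-4a,5-dimethyl-6-(4,4,5,5-tetramethyl-1,3,2-dioxaborolan-2-yl)-4,4a,5,6-tetrahydronaphthalen-2(3H)-one (boron and both methyl groups cis) | CC1(C)OB(OC1(C)C)[C@H]1C=CC2=CC(=O)CC[C@]2(C)[C@H]1C | intermediate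
13 | (4aR,5R,6S)-6-hydroxy-4a,5-dimethyl-4,4a,5,6-tetrahydronaphthalen-2(3H)-one | O[C@H]1C=CC2=CC(=O)CC[C@]2(C)[C@H]1C | intermediate
14 | butanal | CCCC=O | starting material
15 | (S)-2-(hydroxymethyl)butanal | CC[C@H](C=O)CO | intermediate
16 | ethyl (R,E)-4-(hydroxymethyl)hex-2-enoate | CC[C@H](/C=C/C(=O)OCC)CO | intermediate
17 | ethyl (R,E)-4-[(tert-butyldimethylsilyloxy)methyl]hex-2-enoate | CC[C@H](/C=C/C(=O)OCC)CO[Si](C)(C)C(C)(C)C | intermediate
18 | (R,E)-4-[(tert-butyldimethylsilyloxy)methyl]hex-2-en-1-ol | CC[C@H](/C=C/CO)CO[Si](C)(C)C(C)(C)C | intermediate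
19 | (R,E)-4-[(tert-butyldimethylsilyloxy)methyl]hex-2-enal | CC[C@H](/C=C/C=O)CO[Si](C)(C)C(C)(C)C | intermediate
20 | ethyl (2E,4E,6R)-6-[(tert-butyldimethylsilyloxy)methyl]octa-2,4-dienoate | CC[C@H](/C=C/C=C/C(=O)OCC)CO[Si](C)(C)C(C)(C)C | intermediate
21 | (2E,4E,6R)-6-[(tert-butyldimethylsilyloxy)methyl]octa-2,4-dienoic acid | CC[C@H](/C=C/C=C/C(=O)O)CO[Si](C)(C)C(C)(C)C | intermediate
22 | mixed anhydride of 21 with 2,4,6-trichlorobenzoic acid | CC[C@H](/C=C/C=C/C(=O)OC(=O)c1c(Cl)cc(Cl)cc1Cl)CO[Si](C)(C)C(C)(C)C | intermediate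
23 | (1R,2S,8aR)-1,8a-dimethyl-6-oxo-1,2,6,7,8,8a-hexahydronaphthalen-2-yl (2E,4E,6R)-6-[(tert-butyldimethylsilyloxy)methyl]octa-2,4-dienoate | CC[C@H](/C=C/C=C/C(=O)O[C@H]1C=CC2=CC(=O)CC[C@]2(C)[C@H]1C)CO[Si](C)(C)C(C)(C)C | intermediate
24 | potassium C7=C8 enolate of 23 | CC[C@H](/C=C/C=C/C(=O)O[C@H]1C=CC2=CC([O-])=CC[C@]2(C)[C@H]1C)CO[Si](C)(C)C(C)(C)C.[K+] | intermediate
25 | (1R,2S,7R,8aR)-7-hydroxy-1,8a-dimethyl-6-oxo-1,2,6,7,8,8a-hexahydronaphthalen-2-yl (2E,4E,6R)-6-[(tert-butyldimethylsilyloxy)methyl]octa-2,4-dienoate (7-OH trans to the angular methyl) | CC[C@H](/C=C/C=C/C(=O)O[C@H]1C=CC2=CC(=O)[C@H](O)C[C@]2(C)[C@H]1C)CO[Si](C)(C)C(C)(C)C | intermediate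
26 | (1R,2S,8aR)-1,8a-dimethyl-6,7-dioxo-1,2,6,7,8,8a-hexahydronaphthalen-2-yl (2E,4E,6R)-6-[(tert-butyldimethylsilyloxy)methyl]octa-2,4-dienoate | CC[C@H](/C=C/C=C/C(=O)O[C@H]1C=CC2=CC(=O)C(=O)C[C@]2(C)[C@H]1C)CO[Si](C)(C)C(C)(C)C | intermediate
27 | (1R,2S,8aS)-7-hydroxy-1,8a-dimethyl-6-oxo-1,2,6,8a-tetrahydronaphthalen-2-yl (2E,4E,6R)-6-[(tert-butyldimethylsilyloxy)methyl]octa-2,4-dienoate | CC[C@H](/C=C/C=C/C(=O)O[C@H]1C=CC2=CC(=O)C(O)=C[C@]2(C)[C@H]1C)CO[Si](C)(C)C(C)(C)C | intermediate
28 | Septeremophilane E | CC[C@H](/C=C/C=C/C(=O)O[C@H]1C=CC2=CC(=O)C(O)=C[C@]2(C)[C@H]1C)CO | target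

**Step count and risks**

Total step count: 17. Longest linear sequence: 12 (steps 1–8 and 14–17); the side chain takes steps 9–13.

Steps most likely to fail:

1. Step 7 (key step). The allenyl ketone may be diverted before the cycloaddition: cycloisomerisation to a furan by trace palladium, reaction through the oxa-diene or [2+2] mode, oligomerisation, or loss of axial configuration by enolisation. Fallback: the cycloaddition is run at the alcohol oxidation level and the oxidation moved behind it. Setting out from 10, heating in toluene with BHT at 90–110 °C should give the bicyclic allylic alcohol (2R,4aR,5S,6S)-4a,5-dimethyl-6-(4,4,5,5-tetramethyl-1,3,2-dioxaborolan-2-yl)-2,3,4,4a,5,6-hexahydronaphthalen-2-ol F1 through the same tether-enforced transition state. Oxidation of the allylic alcohol with MnO2 then returns to the route at 12. Any F1 formed prematurely during step 6 is funnelled to 12 by the oxidant of step 7 in the same way.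

2. Step 6. Transmetalation of the pinacol boronate to the allenylpalladium alkoxide may be slow, the bis-boronate may couple twice, or chirality transfer may erode through isomerisation of the allenylpalladium intermediate. Fallback: the C1–C2 bond is made first and the allene second, by delivering hydride instead of carbon in the SN2′ step. Because the vinyl group then ends syn to the oxygen, the mirror-image oxirane is needed.
   - Setting out from 6, epoxidation as in step 4 but with the (R)-catalyst should give (2R,3S)-3-[(E)-3-methylpent-3-en-1-yl]oxirane-2-carbaldehyde F2.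
   - Ohira–Bestmann homologation gives (2S,3S)-2-ethynyl-3-[(E)-3-methylpent-3-en-1-yl]oxirane F3.
   - Sonogashira coupling with (E)-2-(2-bromovinyl)-4,4,5,5-tetramethyl-1,3,2-dioxaborolane (Pd(PPh3)2Cl2, CuI, Et3N) gives the enynyl oxirane 2-[(1E)-4-{(2S,3S)-3-[(E)-3-methylpent-3-en-1-yl]oxiran-2-yl}but-1-en-3-yn-1-yl]-4,4,5,5-tetramethyl-1,3,2-dioxaborolane F4.
   - Anti-SN2′ reduction with an N-heterocyclic-carbene copper hydride catalyst and polymethylhydrosiloxane should give (1E,3Ra,6S,9E)-9-methyl-1-(4,4,5,5-tetramethyl-1,3,2-dioxaborolan-2-yl)undeca-1,3,4,9-tetraen-6-ol F5, the carbinol epimer of 10 with the same allene axis.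
   - Oxidation and warming as in step 7 erase the carbinol centre and return to the route at 12.

3. Step 15. The base may deprotonate C3 (ε to the ketone and α to the ester oxygen) instead of C7, causing epimerisation or acyl migration, or it may attack the dienoate. Fallback: a base-free enaminone cleavage replaces the enolate chemistry. Setting out from 23, heating with tert-butoxybis(dimethylamino)methane in toluene at 60 °C should give the enaminone (1R,2S,8aR)-7-[(E)-(dimethylamino)methylidene]-1,8a-dimethyl-6-oxo-1,2,6,7,8,8a-hexahydronaphthalen-2-yl (2E,4E,6R)-6-[(tert-butyldimethylsilyloxy)methyl]octa-2,4-dienoate F6. Photooxygenation (O2, tetraphenylporphyrin, visible light, CH2Cl2, −78 °C) cleaves the electron-rich enamine double bond to the 6,7-dione 26, which tautomerises and returns to the route at 27.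

Further compounds
F1 | step 7 | (2R,4aR,5S,6S)-4a,5-dimethyl-6-(4,4,5,5-tetramethyl-1,3,2-dioxaborolan-2-yl)-2,3,4,4a,5,6-hexahydronaphthalen-2-ol | CC1(C)OB(OC1(C)C)[C@H]1C=CC2=C[C@H](O)CC[C@]2(C)[C@H]1C
F2 | step 6 | (2R,3S)-3-[(E)-3-methylpent-3-en-1-yl]oxirane-2-carbaldehyde | O=C[C@@H]1O[C@H]1CC/C(C)=C/C
F3 | step 6 | (2S,3S)-2-ethynyl-3-[(E)-3-methylpent-3-en-1-yl]oxirane | C#C[C@@H]1O[C@H]1CC/C(C)=C/C
F4 | step 6 | 2-[(1E)-4-{(2S,3S)-3-[(E)-3-methylpent-3-en-1-yl]oxiran-2-yl}but-1-en-3-yn-1-yl]-4,4,5,5-tetramethyl-1,3,2-dioxaborolane | CC1(C)OB(OC1(C)C)/C=C/C#C[C@@H]1O[C@H]1CC/C(C)=C/C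
F5 | step 6 | (1E,3Ra,6S,9E)-9-methyl-1-(4,4,5,5-tetramethyl-1,3,2-dioxaborolan-2-yl)undeca-1,3,4,9-tetraen-6-ol | CC1(C)OB(OC1(C)C)/C=C/C([H])=[C@]=C([H])[C@@H](O)CC/C(C)=C/C
F6 | step 15 | (1R,2S,8aR)-7-[(E)-(dimethylamino)methylidene]-1,8a-dimethyl-6-oxo-1,2,6,7,8,8a-hexahydronaphthalen-2-yl (2E,4E,6R)-6-[(tert-butyldimethylsilyloxy)methyl]octa-2,4-dienoate | CC[C@H](/C=C/C=C/C(=O)O[C@H]1C=CC2=CC(=O)/C(=C/N(C)C)C[C@]2(C)[C@H]1C)CO[Si](C)(C)C(C)(C)C
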